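## Structural features

The target is a labdane: a trans-fused decalin (ring A = C1–C5 and C10, ring B = C5–C10) with a trisubstituted C7=C8 alkene in ring B and, equatorial on C9, a six-carbon chain whose (E)-C13=C14 alkene ends in a primary allylic methyl succinate at C15. Ring A carries an equatorial 2α-hydroxyl and a quaternary C4 with an α-methyl (C18) and an axial β-CH2O-isovalerate (C19) that is syn-axial to the C10 methyl (C20). Four stereocentres are contiguous (C4, C5, C10, C9), two of them quaternary, and C2 stands 1,3 to both C4 and C10. The sensitive parts are the allylic C15 ester (ionisation, allylic transposition), the coexistence of two different esters with one free secondary alcohol, and the C7=C8 alkene, which acid can move to the tetrasubstituted position and which makes C9–H allylic. The real difficulty is the quaternary C4 with its two one-carbon groups differentiated next to C5, together with the need to finish with three oxygens in three different states. The key step uses the position of C3 between the C2 oxygen and C4: as the carbene carbon of a diazoketone it adds across a C4=C18 alkene on a carvone-derived ring B and closes ring A, and the C3–C18 bond of the resulting cyclopropyl ketone is later cut so that C18 remains as the 4α-methyl. Because the 2α-alcohol is the equatorial, thermodynamically preferred epimer, the same electron-transfer reduction can also set C2.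

## Logic of the disconnections

**37 ⇒ 36 ⇒ 34 + 35 ⇒ 33.** The last bonds made are heteroatom bonds: O–Si at C2 (from 36), the C19 O–acyl bond (34 + 35) and O–Si at C19 (from 33). Cutting here leaves the three oxygens separately addressable. The forward steps need a primary alkylsilyl ether that leaves before a secondary arylsilyl ether, and fluoride conditions that spare both esters.

**33 ⇒ 25 + 30.** The C11–C12 bond is cut because it is an sp3–sp3 bond at an allylic carbon. This gives a C11 nucleophile from 25 and a primary allylic bromide 30 that already holds C12–C16, the E alkene and the succinate, removing five carbons and one ester in a convergent step. The forward coupling must be α-selective (no allylic transposition), keep the alkene geometry and leave the esters alone.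

**30 ⇒ 29 ⇒ 28 ⇒ 26 + 27.** C12–Br, C12–O and the C15 O–acyl bond are cut in turn. The fragment comes from two purchasable pieces, and the alkene geometry is fixed by an E-selective allylic hydroxylation of 28.

**25 ⇒ 24 ⇒ 22 ⇒ 20 + 21.** C11–I and C11–O are functional-group changes; the real cut is C9=C11, which returns the C9 carbonyl of 20. C9 is the old carvone carbonyl carbon, so one-carbon olefination is the shortest way to C11. The 9α-hydrogen must come from addition to the α face of 22, opposite the axial C10 methyl, and the reagent must choose the terminal alkene of the diene.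

**20 ⇒ 19 ⇒ 18 ⇒ 16 (through 17).** These are O–Si formation at C2, oxidation state change at C9, and in the reverse sense re-formation of the C3–C18 bond and the C2 carbonyl. The cyclopropyl ketone 16 is the retron for the 4α-methyl. The forward reduction must cleave only the external cyclopropane bond, give the equatorial C2 alcohol, and leave the isolated ring B alkene and the allylic C9 oxygen intact.

**16 ⇒ 15 (key step).** C3–C4 and C3–C18 are cut, which removes ring A and the three-membered ring and leaves a monocyclic diazoketone. The forward step needs a carbene that chooses the 1,1-disubstituted alkene and one face of it. C9 cannot be a ketone in 15: a ketone oxygen 1,4 to the diazoketone carbonyl would capture the carbene as a six-membered carbonyl ylide, and a ring B enone would not survive the electron-transfer opening. 15 therefore holds C9 as a silyl-protected allylic carbinol, and the enone reappears only in 19.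

**15 ⇒ 12 + 13.** The C2–C3 bond is cut to an activated acid and a diazomethane equivalent. The activation must be free of acid so that the silyl ethers of 12 survive.

**12 ⇒ 11 ⇒ 9 ⇒ 8 ⇒ 6 ⇒ 5.** These are two O–Si bonds, ester hydrolysis, the C9 C–H bond (carbonyl reduction), and C19–O made by way of C19–Cl from the isopropenyl methyl. The allylic chlorination must come while ring B is still an enone, so that its alkene is deactivated. The arm is a methyl ester because an acid-labile ester could not be cleaved without losing the silyl ethers.

**5 ⇒ 3 + 4, 3 ⇒ 1 + 2.** C10–C1 and C10–C20 are cut to two enolate alkylations of 1. The order matters: the second electrophile enters anti to the C5 substituent, so methyl first and acetate arm second gives the C10 configuration of the trans-decalin.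

## Other disconnections considered

**Alternative 1:** The cut is C5–C10 and C8–C9, so both rings go at once. In the forward sense the open-chain trienoate A1, an (E)-β-methyl enoate joined through C1–C4 to a 2-silyloxy diene, would be heated to undergo a type 1 intramolecular Diels–Alder reaction to the bicyclic silyl enol ether A2.
- In its favour: one step makes two C–C bonds, both rings and the C5, C9 and C10 centres. The suprafacial rule ties C9 to C10 through the enoate geometry. C11 arrives as an ester, and the enol ether marks C7 for later generation of the C7=C8 alkene.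
- Against it here: the dienophile is β,β-disubstituted, and its carbon C10 must bond to a diene terminus that bears the quaternary C4, so the bond that closes ring A joins two very hindered carbons. The silyloxy diene tolerates little Lewis acid, which leaves only heat. The trans fusion and the π-face are steered only by C2 and C4 of A1. A1 itself needs an enantioselective synthesis of an acyclic quaternary C4.
- Comparison: on bond and stereocentre economy of the key step the cycloaddition is the better plan, and it is also better for C9/C11, which the chosen route needs several steps to build. On structure, the chosen plan takes ring B and C5 from the chiral pool and creates only C4, under control of a rigid neighbour. On mechanism both are concerted and stereospecific, but the carbene adds to an unhindered alkene whereas the cycloaddition must overcome double hindrance. Overall length is expected to be similar because A1 is long to make.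

**Alternative 2:** The cut is C2–C3. The phenyl selenoester A3, which carries C19 as an acrylate ester on the carvone ring, would be treated with Bu3SnH and a radical initiator. The C2 acyl radical adds to the acrylate CH2 (C3) in a 6-endo closure, and the α-ester radical at C4 is reduced to give the diketo ester A4.
- In its favour: it starts from the same chiral pool ring and uses the same alkylations for C10. The nucleophilic acyl radical and the acrylate are polarity-matched, and the endo mode is favoured because the internal alkene carbon is substituted. No diazo compound is needed, and a ring B enone is tolerated, so C9 needs no masking. On that point it is better than the chosen plan.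
- Against it here: C4 emerges as a methine. C18 is absent and has to be added by enolate methylation of the ester in a molecule with two more acidic ketones, which calls for protection of both. The C19 ester must later be reduced selectively.
- Comparison: on structure, the chosen plan makes the quaternary centre in the ring-closing step with its two substituents already differentiated. On mechanism, the radical chain is at least the equal of the metal carbene in functional-group tolerance. On step economy the ring closure is equal, but the later methylation, protection and reduction steps make the sequence after the key step longer.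

**Alternative 3:** The cut is C5–C6 and C1–C10. The allylic acetate A5 would be ionised by a Lewis acid such as SnCl4 at low temperature. The C5=C10 alkene attacks C6 and closes ring B, and the C10 cation is captured by carbon C1 of the enol silane, which closes ring A and gives the ketone A6.
- In its favour: it is the most convergent plan. A6 already has the C7=C8 alkene, the C19 isovalerate, the C2 ketone and a C11–C12 stub on C9, so the product of the key step is closer to the target than in the chosen plan. The E alkene should give the trans fusion through a chair–chair array.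
- Against it here: the enol silane is the best nucleophile in A5 and may be desilylated or may attack the allyl cation directly. The allyl cation is unsymmetrical. The nucleophilic carbon C5 is neopentylic. The stereocentres C4 and C9 flank the reacting alkene and must favour the same folding. The ester carbonyl can intercept the C10 cation. A5 is a long enantioselective target in itself. The equatorial C2 alcohol would still have to be made from A6 in the presence of esters, which excludes dissolving metals.
- Comparison: on structure, alternative 3 needs C4 and C9 beforehand, while the chosen plan needs only C5 of carvone. On mechanism, a stepwise cationic cascade with several competing nucleophiles is less predictable than a single concerted carbene addition. On step economy after the key step, alternative 3 is better; before the key step it is worse.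

Key step: step 9

Remarks on the chemistry:
- Labdane numbering is used for all intermediates; α and β refer to the usual drawing with the C10 methyl (C20) β.
- 3 is used as a mixture of C6 epimers. The C9 carbinol centre of 9–18 is drawn as the expected 9β epimer; either epimer serves, because C9 is oxidised again in step 11.
- TBS = tert-butyldimethylsilyl, TES = triethylsilyl, TBDPS = tert-butyldiphenylsilyl.

## Steps

Step 1
Reactants: 1 (R)-carvone; 2 iodomethane
Product: 3 (5R)-2,6-dimethyl-5-(prop-1-en-2-yl)cyclohex-2-en-1-one (both C6 epimers)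
Conditions: LiN(i-Pr)2, THF, −78 °C; MeI, −78 → 0 °C
Reagents that add atoms: none
Why: Kinetic α′-deprotonation gives the cross-conjugated enolate, which is C-methylated (enolate alkylation); the C6 configuration does not matter because this centre is enolised again in step 2.

Step 2
Reactants: 3 (5R)-2,6-dimethyl-5-(prop-1-en-2-yl)cyclohex-2-en-1-one; 4 methyl bromoacetate
Product: 5 methyl 2-[(1S,6S)-1,3-dimethyl-2-oxo-6-(prop-1-en-2-yl)cyclohex-3-en-1-yl]acetate
Conditions: LiN(i-Pr)2, THF, −78 → −20 °C; BrCH2CO2Me, DMPU, −78 → −20 °C
Reagents that add atoms: none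
Why: Enolate alkylation; the tetrasubstituted enolate is attacked anti to the neighbouring isopropenyl group, so the acetate arm ends trans to it and the methyl cis, which is the C10/C5 relationship of the trans-decalin.

Step 3
Reactants: 5 methyl 2-[(1S,6S)-1,3-dimethyl-2-oxo-6-(prop-1-en-2-yl)cyclohex-3-en-1-yl]acetate
Product: 6 methyl 2-[6-(3-chloroprop-1-en-2-yl)-1,3-dimethyl-2-oxocyclohex-3-en-1-yl]acetate (ring centres as in 5)
Conditions: Ca(OCl)2, CO2 (dry ice), CH2Cl2/H2O, 0 °C
Reagents that add atoms: calcium hypochlorite, [Ca+2].[O-]Cl.[O-]Cl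
Why: Ene-type allylic chlorination by hypochlorous acid: chlorine adds to the terminal CH2 of the electron-rich 1,1-disubstituted alkene and a methyl proton is lost, which shifts the double bond and leaves CH2Cl. The ring alkene is deactivated by the ketone, which is why this step precedes the carbonyl reduction.

Step 4
Reactants: 6 methyl 2-[6-(3-chloroprop-1-en-2-yl)-1,3-dimethyl-2-oxocyclohex-3-en-1-yl]acetate
Product: 8 methyl 2-[6-(3-hydroxyprop-1-en-2-yl)-1,3-dimethyl-2-oxocyclohex-3-en-1-yl]acetate, via allylic acetate 7 (not isolated)
Conditions: KOAc, NaI (cat.), DMF, 60 °C; then K2CO3, MeOH, rt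
Reagents that add atoms: potassium acetate, [K+].CC([O-])=O
Why: SN2 displacement of the primary allylic chloride by acetate, then K2CO3-catalysed transesterification in methanol; the methyl ester of the arm is unchanged by methanolysis.

Step 5
Reactants: 8 methyl 2-[6-(3-hydroxyprop-1-en-2-yl)-1,3-dimethyl-2-oxocyclohex-3-en-1-yl]acetate
Product: 9 methyl 2-[2-hydroxy-6-(3-hydroxyprop-1-en-2-yl)-1,3-dimethylcyclohex-3-en-1-yl]acetate (carbinol OH cis to the ring methyl, i.e. 9β)
Conditions: NaBH4, CeCl3·7H2O, MeOH, −40 → 0 °C
Reagents that add atoms: none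
Why: Luche 1,2-reduction of the hindered enone; hydride should enter anti to the axial C10 methyl and give the 9β-carbinol. The reduction removes the ketone oxygen that would otherwise capture the carbene of step 9 as a six-membered carbonyl ylide.

Step 6
Reactants: 9 methyl 2-[2-hydroxy-6-(3-hydroxyprop-1-en-2-yl)-1,3-dimethylcyclohex-3-en-1-yl]acetate
Product: 11 methyl ester bearing the C19 TBS ether and the C9 TES ether, via mono-TBS ether 10 (not isolated)
Conditions: TBSCl, imidazole, CH2Cl2, 0 °C; then 2,6-lutidine, TESOTf, −78 → 0 °C
Reagents that add atoms: tert-butyldimethylsilyl chloride, CC(C)(C)[Si](C)(C)Cl; triethylsilyl trifluoromethanesulfonate, CC[Si](CC)(CC)OS(=O)(=O)C(F)(F)F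
Why: Graded silylation: the unhindered primary allylic hydroxyl takes the TBS group selectively, then the hindered secondary carbinol is capped with the more reactive silyl triflate. TES is chosen for C9 so that it can later be removed in the presence of the primary TBS ether.

Step 7
Reactants: 11 methyl ester bearing the C19 TBS ether and the C9 TES ether
Product: 12 the corresponding carboxylic acid (C19 TBS ether, C9 TES ether)
Conditions: LiOH·H2O, THF/MeOH/H2O, rt → 40 °C; AcOH to pH 5
Reagents that add atoms: lithium hydroxide, [Li+].[OH-]
Why: Saponification of the methyl ester; both silyl ethers are stable to aqueous LiOH, and the buffered acidification spares the TES ether. A methyl ester is used because acidolysis of a tert-butyl ester would strip the silyl ethers.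

Step 8
Reactants: 12 carboxylic acid (C19 TBS ether, C9 TES ether); 13 (trimethylsilyl)diazomethane
Product: 15 diazomethyl ketone with the 2-(TBS-oxymethyl)allyl arm at C5 and the TES ether at C9, via acid chloride 14 (not isolated)
Conditions: 1-chloro-N,N,2-trimethylprop-1-en-1-amine, CH2Cl2, 0 °C → rt; then TMSCHN2, THF/MeCN, 0 °C → rt
Reagents that add atoms: none
Why: The α-chloroenamine gives the acid chloride under neutral conditions, avoiding HCl that would cleave the TES ether. Acylation of (trimethylsilyl)diazomethane at carbon and loss of the silyl group to chloride gives the diazomethyl ketone (Arndt–Eistert-type acylation).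

Step 9
Reactants: 15 diazomethyl ketone with the 2-(TBS-oxymethyl)allyl arm at C5 and the TES ether at C9
Product: 16 tricyclic cyclopropyl ketone (2-oxo, cyclopropane C3–C4–C18 on the α face, 19-OTBS, 9β-OTES, C7=C8, 5α-H, 10β-CH3)
Conditions: Cu(acac)2 (5 mol %), toluene, 100 °C, slow addition of 15
Reagents that add atoms: none
Why: Cu(acac)2 is reduced by the diazo compound to a monovalent copper species that takes up C3 with loss of N2, and the electrophilic copper carbene adds to the electron-rich 1,1-disubstituted C4=C18 alkene in a concerted, asynchronous [2+1] step; the closest known reaction type is the copper-catalysed intramolecular cyclopropanation of unsaturated α-diazoketones. Ring A closes through the C3–C4 bond in an exo sense (six-membered ring, C18 left outside), and the three-membered ring closes through C3–C18 in the same cheletropic event. C4 is set by the carvone-derived C5 and C10: in the chair-like array with both arms equatorial, the =CH2 group eclipses C5–H (least allylic strain) and lies away from the axial C10 methyl, so C18 ends α and C19 β. C3 is not independent, because a cyclopropane can only be cis-fused to the six-membered ring. The step needs chemoselectivity for C4=C18 over the ring alkene, over C–H insertion and over heteroatom ylides. The tether can reach C7=C8 only through a strained bridged array, copper carbenes insert poorly into C–H bonds, the silyl ether oxygens are hindered, and no ketone oxygen stands 1,4 to the diazoketone carbonyl, so no six-membered carbonyl ylide can form.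

Step 10
Reactants: 16 tricyclic cyclopropyl ketone
Product: 18 trans-decal-7-ene-2α,9β-diol with 4α-CH3 and 4β-CH2OTBS and 8-CH3 and 10β-CH3, via C2 carbinol TES ether 17 (not isolated)
Conditions: Li, NH3(l)/THF, −78 °C; then EtOH, −78 → −33 °C; NH4Cl; then PPTS, MeOH, 0 °C → rt
Reagents that add atoms: none
Why: Dissolving-metal reduction: electron transfer to the cyclopropyl ketone cleaves the external C3–C18 bond, the one that overlaps with the carbonyl π system, so C18 becomes the 4α-methyl. Protonation of the enolate by ethanol and further reduction gives the thermodynamically preferred equatorial 2α-alcohol, since a 2β-oxygen would be syn-axial to both C19 and C20. The isolated C7=C8 alkene and the alkylsilyl ethers are inert, and mild acid methanolysis then removes only the TES group.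

Step 11
Reactants: 18 trans-decal-7-ene-2α,9β-diol
Product: 19 2α-hydroxy-19-(TBS-oxy) trans-decal-7-en-9-one (4α-CH3, 8-CH3, 10β-CH3)
Conditions: MnO2 (activated, excess), CH2Cl2, rt
Reagents that add atoms: none
Why: MnO2 oxidises only the allylic C9 carbinol, which regenerates the ring B enone and leaves the saturated 2α-hydroxyl untouched; the C9 stereocentre is erased here.

Step 12
Reactants: 19 2α-hydroxy-19-(TBS-oxy) trans-decal-7-en-9-one
Product: 20 2α-(TBDPS-oxy)-19-(TBS-oxy) trans-decal-7-en-9-one
Conditions: TBDPSCl, imidazole, DMF, rt
Reagents that add atoms: tert-butyldiphenylsilyl chloride, CC(C)(C)[Si](Cl)(c1ccccc1)c1ccccc1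
Why: Silylation of the only free hydroxyl; TBDPS is chosen so that the primary TBS ether at C19 can later be cleaved in its presence.

Step 13
Reactants: 20 2α-(TBDPS-oxy)-19-(TBS-oxy) trans-decal-7-en-9-one; 21 methyltriphenylphosphonium bromide
Product: 22 9-methylene trans-decal-7-ene (C7=C8–C9=C11 diene) with 2α-OTBDPS and 19-OTBS
Conditions: Ph3PCH3Br, KOt-Bu, toluene, 0 → 90 °C
Reagents that add atoms: none
Why: Wittig methylenation; the C9 ketone has no α′-hydrogen, and the ylide generated with KOt-Bu in hot toluene is the usual recourse for hindered ketones.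

Step 14
Reactants: 22 9-methylene trans-decal-7-ene
Product: 24 C11 primary alcohol (9α-H, CH2OH β on C9, C7=C8, 2α-OTBDPS, 19-OTBS), via B-alkyl-9-BBN adduct 23 (not isolated)
Conditions: 9-BBN, THF, 0 → 50 °C; then NaOH, H2O2, 0 °C → rt
Reagents that add atoms: hydrogen peroxide, OO
Why: Hydroboration–oxidation: the bulky borane adds to the terminal C9=C11 bond of the diene with boron on C11, from the α face opposite the axial C10 methyl, so hydrogen enters C9 α and C11 ends β (equatorial) as in the target. The trisubstituted C7=C8 alkene reacts far more slowly.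

Step 15
Reactants: 24 C11 primary alcohol
Product: 25 C11 primary iodide (9α-H, C7=C8, 2α-OTBDPS, 19-OTBS)
Conditions: I2, PPh3, imidazole, CH2Cl2, 0 °C → rt
Reagents that add atoms: iodine, II
Why: Appel-type iodination converts the primary alcohol into the iodide by SN2 displacement of the oxyphosphonium ion without touching C9.

Step 16
Reactants: 26 3-methylbut-2-en-1-ol; 27 methyl 4-chloro-4-oxobutanoate
Product: 28 methyl 3-methylbut-2-en-1-yl butanedioate
Conditions: pyridine, CH2Cl2, 0 °C → rt
Reagents that add atoms: none
Why: Acylation of the primary allylic alcohol with the half-ester acid chloride puts the final C15 ester in place at the start of the side-chain fragment.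

Step 17
Reactants: 28 methyl 3-methylbut-2-en-1-yl butanedioate
Product: 29 (E)-4-hydroxy-3-methylbut-2-en-1-yl methyl butanedioate
Conditions: SeO2 (cat.), t-BuOOH, CH2Cl2, rt
Reagents that add atoms: tert-butyl hydroperoxide, CC(C)(C)OO; selenium dioxide (oxygen carrier), O=[Se]=O
Why: SeO2-catalysed allylic hydroxylation (ene reaction, then 2,3-sigmatropic shift) is selective for the E-methyl group of a trisubstituted alkene, which fixes the 13E geometry.

Step 18
Reactants: 29 (E)-4-hydroxy-3-methylbut-2-en-1-yl methyl butanedioate
Product: 30 (E)-4-bromo-3-methylbut-2-en-1-yl methyl butanedioate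
Conditions: CBr4, PPh3, CH2Cl2, 0 °C
Reagents that add atoms: carbon tetrabromide, BrC(Br)(Br)Br
Why: Appel bromination of the primary allylic alcohol proceeds by SN2 without allylic transposition or loss of alkene geometry.

Step 19
Reactants: 25 C11 primary iodide; 30 (E)-4-bromo-3-methylbut-2-en-1-yl methyl butanedioate
Product: 33 2α-(TBDPS-oxy)-19-(TBS-oxy)labda-7,13(E)-dien-15-yl methyl butanedioate, via alkyllithium 31 (not isolated), via alkylmagnesium bromide 32 (not isolated)
Conditions: t-BuLi (2.1 equiv), Et2O/pentane, −78 °C; MgBr2·OEt2, −78 → 0 °C; 30, Li2CuCl4 (5 mol %), THF, −78 → −30 °C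
Reagents that add atoms: none
Why: Iodine–lithium exchange, transmetalation to magnesium and Li2CuCl4-catalysed coupling with the primary allylic bromide (copper-catalysed Grignard allylic substitution) should form the C11–C12 bond at the α carbon with retention of the E alkene. At low temperature the bromide reacts far faster than the ester groups.

Step 20
Reactants: 33 2α-(TBDPS-oxy)-19-(TBS-oxy)labda-7,13(E)-dien-15-yl methyl butanedioate
Product: 34 19-hydroxy-2α-(TBDPS-oxy)labda-7,13(E)-dien-15-yl methyl butanedioate
Conditions: HF·pyridine, pyridine, THF, 0 °C → rt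
Reagents that add atoms: none
Why: Fluoride cleavage of silyl ethers: the primary TBS ether is removed by buffered HF·pyridine while the bulkier secondary TBDPS ether and both esters remain.

Step 21
Reactants: 34 19-hydroxy-2α-(TBDPS-oxy)labda-7,13(E)-dien-15-yl methyl butanedioate; 35 3-methylbutanoyl chloride
Product: 36 19-(3-methylbutanoyloxy)-2α-(TBDPS-oxy)labda-7,13(E)-dien-15-yl methyl butanedioate
Conditions: pyridine, DMAP (cat.), CH2Cl2, 0 °C → rt
Reagents that add atoms: none
Why: DMAP-catalysed acylation of the neopentyl-type C19 alcohol; C2 is still silylated, so only C19 is esterified.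

Step 22
Reactants: 36 19-(3-methylbutanoyloxy)-2α-(TBDPS-oxy)labda-7,13(E)-dien-15-yl methyl butanedioate
Product: 37 2α-hydroxy-19-(3-methylbutanoyloxy)labda-7,13(E)-dien-15-yl methyl butanedioate (CNP0118741.1)
Conditions: Bu4NF, AcOH (1:1), THF, rt → 40 °C
Reagents that add atoms: none
Why: Fluoride desilylation buffered with acetic acid removes the TBDPS group without ester cleavage or acyl migration and releases the free 2α-hydroxyl.

## Compound list

1 | (R)-carvone, (5R)-2-methyl-5-(prop-1-en-2-yl)cyclohex-2-en-1-one | CC(=C)[C@@H]1CC=C(C)C(=O)C1 | starting material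
2 | iodomethane | CI | starting material
3 | (5R)-2,6-dimethyl-5-(prop-1-en-2-yl)cyclohex-2-en-1-one, C6 epimers | CC(=C)[C@@H]1CC=C(C)C(=O)C1C | intermediate
4 | methyl bromoacetate | COC(=O)CBr | starting material
5 | methyl 2-[(1S,6S)-1,3-dimethyl-2-oxo-6-(prop-1-en-2-yl)cyclohex-3-en-1-yl]acetate | COC(=O)C[C@]1(C)C(=O)C(C)=CC[C@H]1C(C)=C | intermediate
6 | methyl 2-[6-(3-chloroprop-1-en-2-yl)-1,3-dimethyl-2-oxocyclohex-3-en-1-yl]acetate, ring centres as in 5 | COC(=O)C[C@]1(C)C(=O)C(C)=CC[C@H]1C(=C)CCl | intermediate
7 | methyl 2-[6-(3-acetoxyprop-1-en-2-yl)-1,3-dimethyl-2-oxocyclohex-3-en-1-yl]acetate | COC(=O)C[C@]1(C)C(=O)C(C)=CC[C@H]1C(=C)COC(C)=O | intermediate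
8 | methyl 2-[6-(3-hydroxyprop-1-en-2-yl)-1,3-dimethyl-2-oxocyclohex-3-en-1-yl]acetate | COC(=O)C[C@]1(C)C(=O)C(C)=CC[C@H]1C(=C)CO | intermediate
9 | methyl 2-[2-hydroxy-6-(3-hydroxyprop-1-en-2-yl)-1,3-dimethylcyclohex-3-en-1-yl]acetate, 9β-OH (cis to ring methyl) | COC(=O)C[C@]1(C)[C@@H](O)C(C)=CC[C@H]1C(=C)CO | intermediate
10 | mono-TBS ether of 9 at the primary allylic oxygen (C19) | COC(=O)C[C@]1(C)[C@@H](O)C(C)=CC[C@H]1C(=C)CO[Si](C)(C)C(C)(C)C | intermediate
11 | methyl ester with C19 TBS ether and C9 TES ether | COC(=O)C[C@]1(C)[C@@H](O[Si](CC)(CC)CC)C(C)=CC[C@H]1C(=C)CO[Si](C)(C)C(C)(C)C | intermediate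
12 | carboxylic acid with C19 TBS ether and C9 TES ether | OC(=O)C[C@]1(C)[C@@H](O[Si](CC)(CC)CC)C(C)=CC[C@H]1C(=C)CO[Si](C)(C)C(C)(C)C | intermediate
13 | (trimethylsilyl)diazomethane | C[Si](C)(C)C=[N+]=[N-] | starting material
14 | acid chloride of 12 | ClC(=O)C[C@]1(C)[C@@H](O[Si](CC)(CC)CC)C(C)=CC[C@H]1C(=C)CO[Si](C)(C)C(C)(C)C | intermediate
15 | diazomethyl ketone: carvone-derived ring with the 2-(TBS-oxymethyl)allyl arm at C5, the diazoacetonyl arm and methyl at C10, the TES ether at C9 | [N-]=[N+]=CC(=O)C[C@]1(C)[C@@H](O[Si](CC)(CC)CC)C(C)=CC[C@H]1C(=C)CO[Si](C)(C)C(C)(C)C | intermediate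
16 | tricyclic cyclopropyl ketone: 2-oxo, α-cyclopropane C3–C4–C18, 19-OTBS, 9β-OTES, C7=C8, 5α-H, 10β-CH3 | CC[Si](CC)(CC)O[C@H]1C(C)=CC[C@H]2[C@]3(CO[Si](C)(C)C(C)(C)C)C[C@@H]3C(=O)C[C@]12C | intermediate
17 | trans-decal-7-en-2α-ol with 9β-OTES, 4α-CH3, 4β-CH2OTBS, 8-CH3, 10β-CH3 | CC[Si](CC)(CC)O[C@H]1C(C)=CC[C@H]2[C@@](C)(CO[Si](C)(C)C(C)(C)C)C[C@H](O)C[C@]12C | intermediate
18 | trans-decal-7-ene-2α,9β-diol with 4α-CH3, 4β-CH2OTBS, 8-CH3, 10β-CH3 | O[C@H]1C(C)=CC[C@H]2[C@@](C)(CO[Si](C)(C)C(C)(C)C)C[C@H](O)C[C@]12C | intermediate
19 | 2α-hydroxy-19-(TBS-oxy) trans-decal-7-en-9-one (4α-CH3, 8-CH3, 10β-CH3) | O=C1C(C)=CC[C@H]2[C@@](C)(CO[Si](C)(C)C(C)(C)C)C[C@H](O)C[C@]12C | intermediate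
20 | 2α-(TBDPS-oxy)-19-(TBS-oxy) trans-decal-7-en-9-one | O=C1C(C)=CC[C@H]2[C@@](C)(CO[Si](C)(C)C(C)(C)C)C[C@H](O[Si](c3ccccc3)(c3ccccc3)C(C)(C)C)C[C@]12C | intermediate
21 | methyltriphenylphosphonium bromide | C[P+](c1ccccc1)(c1ccccc1)c1ccccc1.[Br-] | starting material
22 | 9-methylene trans-decal-7-ene with 2α-OTBDPS and 19-OTBS | C=C1C(C)=CC[C@H]2[C@@](C)(CO[Si](C)(C)C(C)(C)C)C[C@H](O[Si](c3ccccc3)(c3ccccc3)C(C)(C)C)C[C@]12C | intermediate
23 | B-(C11-alkyl)-9-borabicyclo[3.3.1]nonane, 9α-H | C1CCC2CCCC1B2C[C@H]3C(C)=CC[C@H]4[C@@](C)(CO[Si](C)(C)C(C)(C)C)C[C@H](O[Si](c5ccccc5)(c5ccccc5)C(C)(C)C)C[C@]34C | intermediate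
24 | C11 primary alcohol, 9α-H, C7=C8, 2α-OTBDPS, 19-OTBS | OC[C@H]1C(C)=CC[C@H]2[C@@](C)(CO[Si](C)(C)C(C)(C)C)C[C@H](O[Si](c3ccccc3)(c3ccccc3)C(C)(C)C)C[C@]12C | intermediate
25 | C11 primary iodide, 9α-H, C7=C8, 2α-OTBDPS, 19-OTBS | IC[C@H]1C(C)=CC[C@H]2[C@@](C)(CO[Si](C)(C)C(C)(C)C)C[C@H](O[Si](c3ccccc3)(c3ccccc3)C(C)(C)C)C[C@]12C | intermediate
26 | 3-methylbut-2-en-1-ol | CC(C)=CCO | starting material
27 | methyl 4-chloro-4-oxobutanoate | COC(=O)CCC(Cl)=O | starting material
28 | methyl 3-methylbut-2-en-1-yl butanedioate | COC(=O)CCC(=O)OCC=C(C)C | intermediate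
29 | (E)-4-hydroxy-3-methylbut-2-en-1-yl methyl butanedioate | COC(=O)CCC(=O)OC/C=C(\C)CO | intermediate
30 | (E)-4-bromo-3-methylbut-2-en-1-yl methyl butanedioate | COC(=O)CCC(=O)OC/C=C(\C)CBr | intermediate
31 | C11 alkyllithium from 25 | [Li]C[C@H]1C(C)=CC[C@H]2[C@@](C)(CO[Si](C)(C)C(C)(C)C)C[C@H](O[Si](c3ccccc3)(c3ccccc3)C(C)(C)C)C[C@]12C | intermediate
32 | C11 alkylmagnesium bromide | Br[Mg]C[C@H]1C(C)=CC[C@H]2[C@@](C)(CO[Si](C)(C)C(C)(C)C)C[C@H](O[Si](c3ccccc3)(c3ccccc3)C(C)(C)C)C[C@]12C | intermediate
33 | 2α-(TBDPS-oxy)-19-(TBS-oxy)labda-7,13(E)-dien-15-yl methyl butanedioate | COC(=O)CCC(=O)OC/C=C(\C)CC[C@H]1C(C)=CC[C@H]2[C@@](C)(CO[Si](C)(C)C(C)(C)C)C[C@H](O[Si](c3ccccc3)(c3ccccc3)C(C)(C)C)C[C@]12C | intermediate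
34 | 19-hydroxy-2α-(TBDPS-oxy)labda-7,13(E)-dien-15-yl methyl butanedioate | COC(=O)CCC(=O)OC/C=C(\C)CC[C@H]1C(C)=CC[C@H]2[C@@](C)(CO)C[C@H](O[Si](c3ccccc3)(c3ccccc3)C(C)(C)C)C[C@]12C | intermediate
35 | 3-methylbutanoyl chloride | CC(C)CC(Cl)=O | starting material
36 | 19-(3-methylbutanoyloxy)-2α-(TBDPS-oxy)labda-7,13(E)-dien-15-yl methyl butanedioate | COC(=O)CCC(=O)OC/C=C(\C)CC[C@H]1C(C)=CC[C@H]2[C@@](C)(COC(=O)CC(C)C)C[C@H](O[Si](c3ccccc3)(c3ccccc3)C(C)(C)C)C[C@]12C | intermediate
37 | 2α-hydroxy-19-(3-methylbutanoyloxy)labda-7,13(E)-dien-15-yl methyl butanedioate | COC(=O)CCC(=O)OC/C=C(\C)CC[C@H]1C(C)=CC[C@H]2[C@@](C)(COC(=O)CC(C)C)C[C@H](O)C[C@]12C | target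

## Step count and least certain steps

Total: 22 steps. Longest linear sequence: 19 steps (steps 1–15 and 19–22, from 1); the side-chain fragment 30 takes three steps (16–18).

**Step 9 (key step).** The copper carbene may be diverted into insertion into the C9–H bond, which the silyloxy group activates, or into ylide formation at the C9 ether oxygen. Face selectivity at C4=C18 may also erode if the rotamer with the CH2OTBS group eclipsing C5–H reacts. Fallback: replace the C9 ether by an electron-poor acetate, which deactivates both the C9–H bond and the oxygen. Starting from 15, selective removal of the TES group (HF·pyridine/pyridine, 0 °C) would give the hydroxy diazoketone F1, and acetylation (Ac2O, pyridine, DMAP) the acetoxy diazoketone F2. Cu(acac)2 would then give the 9β-acetoxy cyclopropyl ketone F3, and K2CO3/MeOH the 9β-hydroxy cyclopropyl ketone F4. Li/NH3/EtOH reduction of F4 returns to the route at 18.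

**Step 10.** The reduction may stall at the C2 ketone if the enolate is not protonated, the allylic C9 oxygen may be lost by reductive cleavage, or the acidic TES removal may also attack the C19 TBS ether. Fallback: separate the two reductions. From 16, SmI2 (THF/HMPA, t-BuOH) would open only the cyclopropyl ketone to the ring-opened 2-oxo TES ether F5. An equilibrating Meerwein–Ponndorf–Verley reduction (Al(Oi-Pr)3, i-PrOH, reflux) would then give the equatorial alcohol and return to the route at 17, which is desilylated to 18 as before.

**Step 13.** The ylide may fail to add to the hindered carbonyl, or it may act as a base and remove a γ-proton (C6) to give a dienolate. Fallback: Peterson olefination. From 20, Me3SiCH2Li with CeCl3 would add to give the β-hydroxysilane F6, and KH in THF would eliminate it to return to the route at 22.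

**Step 14.** Hydrogen delivery to C9 may show poor facial selectivity, or the borane may attack the C7=C8 alkene, because the exocyclic alkene is flanked by a quaternary carbon. Fallback: correct C9 by face-selective protonation. From 22, the hydroboration product would be taken on as a mixture of 24 and the 9-epimeric alcohol F7, and oxidised (Dess–Martin periodinane) to the C11 aldehyde epimer mixture F8. Enolisation with KN(SiMe3)2 at −78 °C and kinetic α-protonation from the less hindered α face would converge both epimers to the 9β-formyl compound F9. NaBH4 returns to the route at 24.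

**Step 19.** The organometallic may attack the γ carbon of 30 (allylic transposition), add to an ester group, or be lost by elimination or homocoupling. Fallback: a sulfone-stabilised carbanion, which alkylates allylic bromides cleanly at the α carbon. From 24, PhSSPh/PBu3 would give the C11 phenyl sulfide F10, and (NH4)6Mo7O24/H2O2 the C11 phenyl sulfone F11. Deprotonation (n-BuLi, THF, −78 °C) and alkylation with 30 would give the C11-sulfonyl coupled ester F12. Reductive desulfonylation (Na(Hg), Na2HPO4, MeOH/THF, −20 °C) returns to the route at 33.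

## Further compounds

F1 | step 9 | hydroxy diazoketone (9β-OH, C19 TBS ether) | [N-]=[N+]=CC(=O)C[C@]1(C)[C@@H](O)C(C)=CC[C@H]1C(=C)CO[Si](C)(C)C(C)(C)C
F2 | step 9 | acetoxy diazoketone (9β-OAc, C19 TBS ether) | [N-]=[N+]=CC(=O)C[C@]1(C)[C@@H](OC(C)=O)C(C)=CC[C@H]1C(=C)CO[Si](C)(C)C(C)(C)C
F3 | step 9 | 9β-acetoxy cyclopropyl ketone (α-cyclopropane C3–C4–C18, 19-OTBS) | CC(=O)O[C@H]1C(C)=CC[C@H]2[C@]3(CO[Si](C)(C)C(C)(C)C)C[C@@H]3C(=O)C[C@]12C
F4 | step 9 | 9β-hydroxy cyclopropyl ketone (α-cyclopropane C3–C4–C18, 19-OTBS) | O[C@H]1C(C)=CC[C@H]2[C@]3(CO[Si](C)(C)C(C)(C)C)C[C@@H]3C(=O)C[C@]12C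
F5 | step 10 | ring-opened 2-oxo TES ether (4α-CH3, 19-OTBS, 9β-OTES) | CC[Si](CC)(CC)O[C@H]1C(C)=CC[C@H]2[C@@](C)(CO[Si](C)(C)C(C)(C)C)CC(=O)C[C@]12C
F6 | step 13 | β-hydroxysilane (9β-OH, 9α-CH2SiMe3) | C[Si](C)(C)C[C@]1(O)C(C)=CC[C@H]2[C@@](C)(CO[Si](C)(C)C(C)(C)C)C[C@H](O[Si](c3ccccc3)(c3ccccc3)C(C)(C)C)C[C@]12C
F7 | step 14 | 9-epimeric C11 alcohol (9β-H) | OC[C@@H]1C(C)=CC[C@H]2[C@@](C)(CO[Si](C)(C)C(C)(C)C)C[C@H](O[Si](c3ccccc3)(c3ccccc3)C(C)(C)C)C[C@]12C
F8 | step 14 | C11 aldehyde, mixture of C9 epimers | O=CC1C(C)=CC[C@H]2[C@@](C)(CO[Si](C)(C)C(C)(C)C)C[C@H](O[Si](c3ccccc3)(c3ccccc3)C(C)(C)C)C[C@]12C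
F9 | step 14 | 9β-formyl compound (9α-H) | O=C[C@H]1C(C)=CC[C@H]2[C@@](C)(CO[Si](C)(C)C(C)(C)C)C[C@H](O[Si](c3ccccc3)(c3ccccc3)C(C)(C)C)C[C@]12C
F10 | step 19 | C11 phenyl sulfide | c1ccccc1SC[C@H]1C(C)=CC[C@H]2[C@@](C)(CO[Si](C)(C)C(C)(C)C)C[C@H](O[Si](c3ccccc3)(c3ccccc3)C(C)(C)C)C[C@]12C
F11 | step 19 | C11 phenyl sulfone | O=S(=O)(c1ccccc1)C[C@H]1C(C)=CC[C@H]2[C@@](C)(CO[Si](C)(C)C(C)(C)C)C[C@H](O[Si](c3ccccc3)(c3ccccc3)C(C)(C)C)C[C@]12C
F12 | step 19 | C11-sulfonyl coupled ester (C11 epimers) | COC(=O)CCC(=O)OC/C=C(\C)CC(S(=O)(=O)c1ccccc1)[C@H]1C(C)=CC[C@H]2[C@@](C)(CO[Si](C)(C)C(C)(C)C)C[C@H](O[Si](c3ccccc3)(c3ccccc3)C(C)(C)C)C[C@]12C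
A1 | alternative 1 | methyl (2E,8E,10Z)-5,10-bis(TBS-oxy)-7-[(4-methoxybenzyloxy)methyl]-3,7-dimethyldodeca-2,8,10-trienoate | COC(=O)/C=C(\C)C[C@@H](O[Si](C)(C)C(C)(C)C)C[C@](C)(COCc1ccc(OC)cc1)/C=C/C(O[Si](C)(C)C(C)(C)C)=C/C
A2 | alternative 1 | trans-fused bicyclic silyl enol ether with the C9 methyl ester | COC(=O)[C@H]1[C@@H](C)C(O[Si](C)(C)C(C)(C)C)=C[C@H]2[C@@](C)(COCc3ccc(OC)cc3)C[C@H](O[Si](C)(C)C(C)(C)C)C[C@]12C
A3 | alternative 2 | Se-phenyl selenoester of the carvone-derived acid with a 2-(methoxycarbonyl)vinyl group at C5 | O=C([Se]c1ccccc1)C[C@]1(C)C(=O)C(C)=CC[C@H]1C(=C)C(=O)OC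
A4 | alternative 2 | 2,9-dioxo trans-decal-7-ene with the C19 methyl ester on C4 (C4–H) | O=C1C(C)=CC[C@H]2[C@@H](C(=O)OC)CC(=O)C[C@]12C
A5 | alternative 3 | open-chain (Z)-allylic acetate with the (E)-C5=C10 alkene and the C2 trimethylsilyl enol ether | CC(=O)OC/C=C(/C)[C@H](CCO[Si](c1ccccc1)(c1ccccc1)C(C)(C)C)/C(C)=C/[C@@](C)(COC(=O)CC(C)C)CC(O[Si](C)(C)C)=C
A6 | alternative 3 | 2-oxo trans-decal-7-ene with C19 isovalerate and C12 TBDPS ether | CC(C)(C)[Si](OCC[C@H]1C(C)=CC[C@H]2[C@@](C)(COC(=O)CC(C)C)CC(=O)C[C@]12C)(c1ccccc1)c1ccccc1
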